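The constants used here stand for no real mixture; what happens was integrated by code.

Follow one substrate molecule and ask at its fork whether it meets dissolved gas before it falls to side product A.

    target ⇌ isomer of the product (K1 = 0.35, k1 = 0.0027 /min)
    substrate + target → side product B (k2 = 0.73 /M/min)
    substrate → side product A (k3 = 0.018 /min)
    gas phase ⇌ dissolved gas, rate k4*(csat - [dissolved gas]) (k4 = 0.023 /min, csat = 1.9 mM)
    substrate + dissolved gas → target (k5 = 11 /M/min)
    dissolved gas + protic impurity → quenched reagent (k6 = 0.32 /M/min)

substrate 20 mM; gas phase 1.9 mM (held); protic impurity 10.0 mM; time 5.0 h

- in percentages every species weighs as the substrate in it: one side product B counts as two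
- at the start none of the gas is dissolved
- run time (flask): 5.0 h

- how much target there is at 5.0 h, in percent of the substrate charged
- the change that raises the amount of target at 5.0 h, in percent of the substrate charged most ("none" if none brings more than 2 percentage points) (Wednesday's / Friday's / none)
- amount of target at 5.0 h, in percent of the substrate charged, after Friday's

- Wednesday's: doubling the saturation concentration of gas phase, all else as stated
- Friday's: doubling the transfer coefficient of step 4, all else as stated

1. Let c be the dissolved gas concentration. At the fork, the molecule takes up gas at 11 /M/min times c and falls to side product A at 0.018 /min. Its chance of becoming target is therefore c/(c + h), a partition ratio, where h is the even level 1.64 mM.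

2. Take the fast extreme, where passage is so quick that c stands at saturation, 1.9 mM. The chance at the fork is then 53.7%.

3. Take the slow extreme, where substrate captures each dissolved molecule at once and c stays near zero. Target then equals the gas delivered while substrate lasts, and a substrate lifetime is 55.6 min. Call the gas entering empty solution during that lifetime, as a share of the charge, the supply share S: 12.1%.

4. Place the flask between them. Capture by the charged substrate runs at 0.220 /min, faster than transfer at 0.023 /min, so the flask starts near the slow extreme. Loss of gas to the protic impurity runs at 0.003200 /min, slower than capture, so set it aside.

5. Commit to y near S: gas arriving after one lifetime adds some target, while side product B and the isomer take some away. Both changes double S to 24.2%, but Wednesday's also lifts the fast extreme to 69.9%, while Friday's leaves it at 53.7%. So choose Wednesday's, and put yb between S and 24.2%.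

The forecast gave 12%, Wednesday's and 14.5%: “The run is gas-transfer limited”.

The simulation gives y = 10.6%, best = Wednesday's (a gain of 6.6 percentage points against 4.5 points for Friday's) and yb = 15.1%.

In this flask, the pace of the uptake of gas phase as dissolved gas holds target down: making that uptake a thousand times as fast lifts target from 10.6% to 31.7%, the largest single effect among the simulated removals. That gain is 24% of what is missing from the full charge. In the neighbour flask with 50 mM of substrate, the same gas meets a larger charge, so S falls to 4.86%; that neighbour flask gives 5.35%.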